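The readings come from a simulation from invented constants, and the scatter is random.

A flat substrate column is a trap: in percent it looks like a stopped flask, so I asked instead how many time constants of loss the flask had run through.

in all of them: catalyst 150 mM

| run | substrate | solid reagent | remark | time |
|---|---|---|---|---|
| zeta | 1 M (fed, over 4.0 h) | 1.4 M | run made earlier |  |
| alpha | 1 M (fed, over 4.0 h) | 2.2 M | run made earlier |  |
| flask | 1.0 M (fed, over 4.0 h) | 1.00 M |  | 20 h |

| run | time / h | substrate / % | target / % |
|---|---|---|---|
| zeta | 2.00 | 48.2 | 1.2 |
| zeta | 5.00 | 99.2 | 0.5 |
| zeta | 10.0 | 99.0 | 0 |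
| zeta | 15.0 | 99.3 | 0 |
| zeta | 20.0 | 95.3 | 1.2 |
| alpha | 4.00 | 100.0 | 0 |
| alpha | 8.00 | 99.4 | 0.8 |
| alpha | 12.0 | 98.6 | 0 |
| alpha | 15.0 | 99.4 | 0.4 |
| alpha | 20.0 | 97.4 | 1.3 |

(scatter of a reading: 1 percentage point)

1. amount of substrate in percent of the substrate charged, at 2.0 h, 6.0 h, 12 h and 20 h

- given per volume of solution although it is solid: solid reagent
- the numbers in the tables scatter with a standard deviation of 1 percentage point
- at the start none of the solid reagent is in solution
- percentages count the whole charge, also what has not yet gone in

After the feed, each run had its hold, and I folded hold and loss into one number, the hold number D, the hold time over the time constant of substrate loss (a Damköhler number). I took it as the mean, over the zeta and alpha runs, of the logarithm of charge over substrate left at 20.0 h: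

D = 0.0372, decadic logarithm −1.43

τ = hold / D = 430 h

The hold thus took up 0.0372 of one time constant, so I expected the substrate to fall by about that fraction.

Was one number enough? Not during the feed, where I counted the substrate by the ratio of time to dosing time, 50.0% at 2.0 h. The two runs gave 0.0481 and 0.0263, but their readings lie 2.1 percentage points apart against a scatter of 1 point on each, so I read no trend with solid reagent. This flask, though, holds less solid reagent than either run. My course for it was 99.5% at 6.0 h, 98.2% at 12 h and 96.3% at 20 h.

The forecast gave 50%, 99%, 99% and 95%, on the ground that “the solid loading has little effect”; its last value stands lower than mine.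

The flask gave 50.0%, 99.7%, 98.8% and 97.1%, and the forecast held.

    substrate + coupling partner + catalyst → catalyst + target (k = 0.00140 /M²/min)
    solid reagent ⇌ coupling partner, rate k2*(cs2 - [coupling partner]) while solid is left; crystals form when [coupling partner] > cs2 (solubility = 0.140 M, k = 5.10 × 10⁻⁴ /min)
    substrate + coupling partner → uncatalysed product (k = 7.40 × 10⁻⁴ /M/min)

This flask's own D came to 0.0294, and a second flask with twice the catalyst stood at 96.7%, a D of 0.0336. In this flask the half-life of substrate by the catalysed step at 9.15 h was 84 d, far longer than the 20 h of the run, and at 20.0 h it held 0.637% target beside 2.24% uncatalysed product.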